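## Structural features

The target is an isoflavanone: a chroman-4-one (benzene ring A fused to the dihydropyranone ring C) that carries the aryl ring B on C3 through the C3–C1' single bond. Ring A bears a methoxy group at C7 and a 3-methylbut-2-enyl (prenyl) chain at C6. Ring B bears a free hydroxyl at C2' and a methoxy group at C4'. C3 is the only stereocentre and is S (priorities C4 > C2 > C1' > H), so no relative configuration has to be controlled. It is, however, tertiary, benzylic and α to the C4 ketone, with the 2'-phenol close by, so it enolises and racemises readily under base and more slowly under acid. The fragile groups are the trisubstituted alkene of the prenyl chain (no strong acid, no hydrogenation, limited tolerance of electrophilic halogen), the β-aryloxy ketone unit O1–C2–C3–C4 (ring opening by retro-oxa-Michael reaction under base) and the free phenol. The real difficulty is therefore to create C3 late under kinetic control and to keep it through the last deprotection, and to build ring C without the acid-mediated acylations that a prenylated ring A would not survive. The key step uses the fact that C4 is a single carbonyl carbon between C4a of ring A and C3. With O1–C2 already in place as an aryl ether tether, C4 can enter as carbon monoxide between an aryl–iodine bond at C4a and a carbene centre at C3, which closes ring C at the flat isoflavone stage.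

## Logic of the disconnections

**17 ⇒ 16.** The O2'–Si bond is cut. The 2'-oxygen has to be masked from the etherification onwards, because a free 2'-phenoxide would close onto C2 or hold base next to C3–H. A bulky trialkylsilyl group is the mask that can leave under buffered, nearly neutral conditions. Nothing is gained in skeleton, but every earlier base-mediated step becomes possible. The forward step must never leave an unprotonated phenoxide beside the acidic C3–H.

**16 ⇒ 15.** The C3–H bond is cut. The only stereocentre is a CH acid, so it is made from the planar enol derivative 15 by addition of a proton to one face of C3. This removes the stereochemical problem from all earlier compounds. The forward step needs a chiral proton source that outruns the achiral one, and conditions under which 16 does not enolise again.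

**15 ⇒ 14.** The C2–H and O4–Si bonds are cut. 15 is the 1,4-adduct of a hydrosilane to the enone of 14, so the reduction and the formation of the enol derivative are one operation. The construction target becomes 14, which is flat, robust and free of stereochemistry. The forward step must be 1,4-selective on a vinylogous ester and must leave the isolated alkene alone.

**14 ⇒ 11 + 12.** The C4a–C4 and C3–C4 bonds are cut. C4 is removed as 12, which leaves 11, where C4a carries iodine and C3 is a masked carbene (released through 13), and the O1–C2 ether holds both ends in reach. Ring C, the ketone and two C–C bonds then come from an acyclic ether and a gas, with no acid-mediated acylation of the prenylated ring. The forward step must take up 12 before the carbene is transferred and must end by loss of a C2 hydrogen, not of O1.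

**11 ⇒ 9 + 10.** The C3=N bond is cut. The carbene precursor is the condensation product of 9 and 10. Placing this cut directly before the key step keeps the base-sensitive sulfonylhydrazone out of the alkylation. The forward step is a condensation at an ortho-substituted aryl ketone that must not disturb the silyl ether or the α-aryloxy group.

**9 ⇒ 4 + 8.** The O1–C2 bond is cut. This divides 9 into 4 (ring A) and 8 (ring B with C2 and C3), two pieces of similar size, and makes the synthesis convergent. The forward displacement needs only mild base. With the 2'-oxygen silylated in 8, the bromide can be attacked only by the phenoxide of 4.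

**4 ⇒ 3 ⇒ 1 + 2.** The C4a–I bond is cut first, then the aryl–CH2 bond of the side chain. In 3 the carbon that must carry iodine is ortho to the hydroxyl and para to the methoxy group, and the para position of the phenol is occupied, so iodination is directed there. 3 is the cross-coupling product of 1 and 2, both commercial, so the substitution pattern of ring A is bought and not made. The demands are attack of the electrophile on the ring and not on the alkene, and coupling at the unsubstituted terminus of the allyl unit.

**8 ⇒ 6 ⇒ 5.** The C2–Br bond and the O2'–Si bond are cut. 8 is the α-bromide of 6 and is reached through 7, so that bromine goes to C2 and not into the activated ring. 6 is the silyl ether of commercial 5, which already holds ring B with both oxygens and the two-carbon unit C2–C3. The forward steps need a silylating agent strong enough for a hydrogen-bonded phenol, and one equivalent of brominating agent.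

## Other disconnections considered

**Alternative 1:** The cut is the C2–C3 bond. C2 is taken from the methyl group of an ortho-methoxy substituent on ring A, so O1–C2 is present from the start as an anisole.

- **Forward step:** the α-aryl-α-diazoketone A1 would be decomposed by Rh2(PTTL)4 (divalent rhodium), using the enantiomer that gives the 3S ketone. The carbenoid at C3 would insert into a methyl C–H bond, closing ring C and creating C3 in one event to give the silyl ether A2, one desilylation away from 17.
- **In favour:** ring closure and stereocentre come in the same step, there is no isoflavone detour and no gas. The endgame is one step against three in the chosen plan, so after the ring closure this alternative is better on step economy. Before the ring closure the two are about equal, since the ketone skeleton of A1 must be assembled and subjected to diazo transfer, roughly as many operations as the way to 11.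
- **Against:** the carbenoid sits where the methoxy oxygen can reach it through a five-membered transition state. Attack on that lone pair (oxonium ylide, then methyl shift) would compete with the six-membered insertion into an unactivated primary C–H bond. Wolff rearrangement and cyclopropanation of the prenyl alkene are further outlets. The new stereocentre arises at the carbenoid carbon itself, where enantiocontrol is less secure than at the C–H carbon and where a metal-bound enol could erase it.
- **Comparison:** both plans pass through a metal carbene at C3. In the chosen plan it is consumed by a 1,2-acyl shift inside a palladacycle, which asks less of the substrate than insertion into a methyl group but delivers no stereocentre. Structurally the alternative is the more economical reading of the molecule. The chosen plan is the more modular one, because rings A and B are joined by a simple etherification.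

**Alternative 2:** The cut goes through ring B itself (C2'–C3', C4'–C5' and C1'–C2').

- **Forward step:** irradiation of the chromonyl diazoketone A3 would trigger a Wolff rearrangement to a vinylketene. This would add methoxyacetylene A4 in a [2+2] sense, and four-electron ring opening, six-electron ring closure and tautomerisation would give the hydroxyisoflavone A5.
- **In favour:** the resorcinol pattern of ring B follows from the mechanism and the 2'-hydroxyl emerges free, so no protecting group is needed there. On that point it is better than the chosen plan. No transition metal and no CO are used. A5 stands at the same oxidation level as 14, so the endgame is of equal length.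
- **Against:** the key step builds a benzene ring that 5 supplies ready-made. A3 needs a preformed 3-functionalised chromone that already carries the prenyl group, and the usual formylating routes to such chromones are acidic. A4 is volatile and labile. The irradiation has to be run in the presence of the chromone chromophore and two alkenes. The free phenol of A5 beside the enone would have to be silylated or tolerated in the reduction and protonation sequence.
- **Comparison:** on mechanism the pericyclic cascade has a more predictable regiochemistry than an organometallic sequence whose steps must occur in the right order. On structure the alternative spends its main effort on the least demanding ring. On step economy it is several steps longer.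

**Alternative 3:** The cut removes C3–C4 and O1–C2 together.

- **Forward step:** photolysis of the benzodioxinone A6 would release, by cycloreversion, the ortho-quinoid ketene A8. This would add as a heterodiene across the enol ether A7 to give the 2-methoxyisoflavanone A9 as a racemic mixture of diastereomers.
- **In favour:** it is the most convergent plan. Two fragments of equal size are united in the ring-forming step itself, where the chosen plan needs a separate etherification, so on convergence it is better. No metal and no CO are used. The regiochemistry follows from polarity (ketene carbon to the aryl-bearing carbon of A7, phenolic oxygen to its methoxy-bearing carbon).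
- **Against:** quinoketenes are mostly intercepted by heteroatom nucleophiles. A [4+2] addition to a β-aryl enol ether would have to compete with [2+2] addition at the ketene and with dimerisation. A7 absorbs light and would isomerise. A9 is an acetal at C2 and racemic, so the 2-methoxy group must be eliminated to reach 14 before the same three final steps. The endgame is therefore one step longer.
- **Comparison:** the two plans are equal in that neither sets C3 in its key step and both converge on 14. The alternative is mechanistically simpler but rests on a less secure cycloaddition. The chosen plan is shorter after ring closure.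

Key step: step 7

**Remarks on the chemistry**

- C3 of the target is S. Iodine in 4 lies ortho to the hydroxyl and para to the methoxy group, so that C4a, the 7-methoxy and the 6-prenyl group of the chromone come out correctly.
- The sense of induction in step 9 is an assumption. The route is written with the (R)-catalyst; if a pilot run shows the R ketone, the (S)-catalyst, equally accessible, is used.
- The C=N geometry of 11 is not defined and is immaterial.

## Route

Step 1
Reactants: 1 4-bromo-3-methoxyphenol; 2 prenylboronic acid pinacol ester
Product: 3 3-methoxy-4-(3-methylbut-2-enyl)phenol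
Conditions: PdCl2(IPent)(3-chloropyridine) (2 mol %; IPent = 1,3-bis[2,6-di(pentan-3-yl)phenyl]imidazol-2-ylidene), KOH (5 M aq), THF, 70 °C
Reagents that add atoms: none
Why: Suzuki–Miyaura coupling of an allylboronate; this bulky carbene–palladium system is the one documented to couple 3,3-disubstituted allylboronates at the unsubstituted α-carbon (linear prenyl), and the phenol is carried through as its phenoxide.

Step 2
Reactants: 3 3-methoxy-4-(3-methylbut-2-enyl)phenol
Product: 4 2-iodo-5-methoxy-4-(3-methylbut-2-enyl)phenol
Conditions: NIS (1.0 equiv), CH2Cl2, −20 → 0 °C, dark
Reagents that add atoms: N-iodosuccinimide, O=C1CCC(=O)N1I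
Why: Electrophilic aromatic iodination; the carbon ortho to the hydroxyl and para to the methoxy group is the most activated open site (the para position of the phenol is blocked and the site between the two oxygens is hindered), and the ring should outcompete the remote alkene, whose iodonium formation is reversible in a non-nucleophilic solvent.

Step 3
Reactants: 5 paeonol (1-(2-hydroxy-4-methoxyphenyl)ethanone)
Product: 6 1-[4-methoxy-2-(triisopropylsilyloxy)phenyl]ethanone
Conditions: TIPSOTf, 2,6-lutidine, CH2Cl2, 0 °C → rt
Reagents that add atoms: triisopropylsilyl trifluoromethanesulfonate, CC(C)[Si](OS(=O)(=O)C(F)(F)F)(C(C)C)C(C)C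
Why: O-silylation of a hydrogen-bonded phenol with a silyl triflate and a hindered pyridine base; the bulky triisopropylsilyl group is chosen because it should resist carbonate, phenoxide and silyl migration to nitrogen in the later steps and still leave with buffered fluoride.

Step 4
Reactants: 6 1-[4-methoxy-2-(triisopropylsilyloxy)phenyl]ethanone
Product: 8 2-bromo-1-[4-methoxy-2-(triisopropylsilyloxy)phenyl]ethanone, via trimethylsilyl enol ether 7 (not isolated)
Conditions: TMSOTf, Et3N, CH2Cl2, 0 °C; then NBS (1.0 equiv), 0 °C
Reagents that add atoms: trimethylsilyl trifluoromethanesulfonate, C[Si](C)(C)OS(=O)(=O)C(F)(F)F (its silyl group is carried only by 7); N-bromosuccinimide, O=C1CCC(=O)N1Br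
Why: Soft enolisation to the silyl enol ether and its bromination by NBS; passing through 7 directs bromine to the methyl carbon and not into the electron-rich ring, and no HBr is formed that could attack the silyl ether.

Step 5
Reactants: 4 2-iodo-5-methoxy-4-(3-methylbut-2-enyl)phenol; 8 2-bromo-1-[4-methoxy-2-(triisopropylsilyloxy)phenyl]ethanone
Product: 9 2-[2-iodo-5-methoxy-4-(3-methylbut-2-enyl)phenoxy]-1-[4-methoxy-2-(triisopropylsilyloxy)phenyl]ethanone
Conditions: K2CO3, acetone, 0 °C → rt
Reagents that add atoms: none
Why: Williamson ether synthesis; displacement of an α-keto bromide by a phenoxide is fast near room temperature, and with the 2'-oxygen silylated only the phenoxide of 4 can attack the CH2Br carbon.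

Step 6
Reactants: 9 2-[2-iodo-5-methoxy-4-(3-methylbut-2-enyl)phenoxy]-1-[4-methoxy-2-(triisopropylsilyloxy)phenyl]ethanone; 10 tosylhydrazide
Product: 11 N'-{2-[2-iodo-5-methoxy-4-(3-methylbut-2-enyl)phenoxy]-1-[4-methoxy-2-(triisopropylsilyloxy)phenyl]ethylidene}-4-methylbenzenesulfonohydrazide (N-tosylhydrazone of 9)
Conditions: PPTS (5 mol %), THF–MeOH, 50 °C
Reagents that add atoms: none
Why: Condensation of a ketone with a sulfonyl hydrazide under weak acid catalysis; without base the α-aryloxy group cannot be eliminated and the aryl silyl ether is not attacked.

Step 7
Reactants: 11 N-tosylhydrazone of 9; 12 carbon monoxide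
Product: 14 7-methoxy-3-[4-methoxy-2-(triisopropylsilyloxy)phenyl]-6-(3-methylbut-2-enyl)chromen-4-one, via diazo compound 13 (not isolated)
Conditions: Pd(PPh3)4 (10 mol %), K2CO3 (3 equiv), CO (5 bar), 1,4-dioxane, 40 °C then 80 °C
Reagents that add atoms: none
Why: Proposed new method: zerovalent palladium should insert into the C4a–I bond and the electron-rich arylpalladium iodide should take up CO to an aroylpalladium species (C4a–C4), while K2CO3 slowly turns the sulfonylhydrazone into diazo compound 13 (Bamford–Stevens reaction). Loss of N2 at palladium should give a carbene at C3 inside a seven-membered palladacycle, and 1,2-migration of the acyl group from palladium to the carbene carbon forms C3–C4 and closes ring C, a formal 6-exo closure onto the Pd=C carbon. The resulting C3-palladium enolate has its only β-hydrogens on C2, and β-hydride elimination gives the C2=C3 bond of the chromone and, with base, zerovalent palladium again. The closest known reaction is the intermolecular three-component coupling of aryl iodides, CO and ketone N-tosylhydrazones to α,β-unsaturated ketones, which the ether tether here turns into a ring closure. No stereocentre is formed. CO insertion must precede carbene transfer, since a free arylpalladium would close the five-membered ring instead; the CO pressure, the fast migration of an electron-rich aryl group to CO and the slow heterogeneous release of 13 at a staged temperature are meant to secure this. β-Hydride elimination must beat loss of the ring oxygen, which is expected because a C2–H bond can become syn-coplanar with C3–Pd while the endocyclic C2–O1 bond cannot, and because the product is a conjugated 4-pyranone. The triisopropylsilyl ether should survive dry carbonate in dioxane and is too bulky to migrate to the hydrazone nitrogen.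

Step 8
Reactants: 14 7-methoxy-3-[4-methoxy-2-(triisopropylsilyloxy)phenyl]-6-(3-methylbut-2-enyl)chromen-4-one
Product: 15 4-[dimethyl(phenyl)silyloxy]-7-methoxy-3-[4-methoxy-2-(triisopropylsilyloxy)phenyl]-6-(3-methylbut-2-enyl)-2H-chromene
Conditions: PhMe2SiH (1.5 equiv), RhCl(PPh3)3 (2 mol %), toluene, 60 °C; filtration through neutral alumina under argon
Reagents that add atoms: dimethylphenylsilane, C[SiH](C)c1ccccc1
Why: Rhodium-catalysed 1,4-hydrosilylation of an enone with a monohydrosilane (hydride to the β-carbon C2, silicon to the carbonyl oxygen); the isolated trisubstituted alkene and the aryl ethers are inert under these conditions, and the small silyl group keeps the enol ether reactive for step 9.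

Step 9
Reactants: 15 4-[dimethyl(phenyl)silyloxy]-7-methoxy-3-[4-methoxy-2-(triisopropylsilyloxy)phenyl]-6-(3-methylbut-2-enyl)-2H-chromene
Product: 16 (3S)-7-methoxy-3-[4-methoxy-2-(triisopropylsilyloxy)phenyl]-6-(3-methylbut-2-enyl)chroman-4-one
Conditions: (R)-3,3'-bis(2,4,6-triisopropylphenyl)-1,1'-binaphthyl-2,2'-diyl N-triflyl thiophosphoramide (5 mol %), PhOH (1.1 equiv), toluene, −20 °C → rt
Reagents that add atoms: none
Why: Catalytic enantioselective protonation of the silyl enol ether of an α-aryl cyclic ketone by a chiral BINOL-derived N-triflyl thiophosphoramide, with phenol as the stoichiometric proton source and silyl acceptor; the chiral acid delivers the proton to one face of C3 from within the pocket of its 3,3'-aryl groups, which sets C3 as S, and phenol then takes the silyl group and regenerates the acid.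

Step 10
Reactants: 16 (3S)-7-methoxy-3-[4-methoxy-2-(triisopropylsilyloxy)phenyl]-6-(3-methylbut-2-enyl)chroman-4-one
Product: 17 (3S)-3-(2-hydroxy-4-methoxyphenyl)-7-methoxy-6-(3-methylbut-2-enyl)chroman-4-one (CNP0208718.1)
Conditions: Bu4NF (1.1 equiv), AcOH (2 equiv), THF, 0 °C
Reagents that add atoms: none
Why: Fluoride cleavage of an aryl silyl ether; with acetic acid in excess the liberated phenoxide is protonated at once, so no base able to enolise C3–H builds up and the configuration should be kept.

## Compound list

1 | 4-bromo-3-methoxyphenol | COc1cc(O)ccc1Br | starting material
2 | prenylboronic acid pinacol ester (4,4,5,5-tetramethyl-2-(3-methylbut-2-enyl)-1,3,2-dioxaborolane) | CC(C)=CCB1OC(C)(C)C(C)(C)O1 | starting material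
3 | 3-methoxy-4-(3-methylbut-2-enyl)phenol | COc1cc(O)ccc1CC=C(C)C | intermediate
4 | 2-iodo-5-methoxy-4-(3-methylbut-2-enyl)phenol | COc1cc(O)c(I)cc1CC=C(C)C | intermediate
5 | paeonol (1-(2-hydroxy-4-methoxyphenyl)ethanone) | CC(=O)c1ccc(OC)cc1O | starting material
6 | 1-[4-methoxy-2-(triisopropylsilyloxy)phenyl]ethanone | CC(=O)c1ccc(OC)cc1O[Si](C(C)C)(C(C)C)C(C)C | intermediate
7 | {1-[4-methoxy-2-(triisopropylsilyloxy)phenyl]ethenyloxy}trimethylsilane (not isolated) | C=C(O[Si](C)(C)C)c1ccc(OC)cc1O[Si](C(C)C)(C(C)C)C(C)C | intermediate
8 | 2-bromo-1-[4-methoxy-2-(triisopropylsilyloxy)phenyl]ethanone | BrCC(=O)c1ccc(OC)cc1O[Si](C(C)C)(C(C)C)C(C)C | intermediate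
9 | 2-[2-iodo-5-methoxy-4-(3-methylbut-2-enyl)phenoxy]-1-[4-methoxy-2-(triisopropylsilyloxy)phenyl]ethanone | COc1ccc(C(=O)COc2cc(OC)c(CC=C(C)C)cc2I)c(O[Si](C(C)C)(C(C)C)C(C)C)c1 | intermediate
10 | tosylhydrazide (4-methylbenzenesulfonohydrazide) | Cc1ccc(S(=O)(=O)NN)cc1 | starting material
11 | N-tosylhydrazone of 9 | COc1ccc(C(COc2cc(OC)c(CC=C(C)C)cc2I)=NNS(=O)(=O)c2ccc(C)cc2)c(O[Si](C(C)C)(C(C)C)C(C)C)c1 | intermediate
12 | carbon monoxide | [C-]#[O+] | starting material
13 | 1-{2-diazo-2-[4-methoxy-2-(triisopropylsilyloxy)phenyl]ethoxy}-2-iodo-5-methoxy-4-(3-methylbut-2-enyl)benzene (not isolated) | COc1ccc(C(=[N+]=[N-])COc2cc(OC)c(CC=C(C)C)cc2I)c(O[Si](C(C)C)(C(C)C)C(C)C)c1 | intermediate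
14 | 7-methoxy-3-[4-methoxy-2-(triisopropylsilyloxy)phenyl]-6-(3-methylbut-2-enyl)chromen-4-one | COc1ccc(-c2coc3cc(OC)c(CC=C(C)C)cc3c2=O)c(O[Si](C(C)C)(C(C)C)C(C)C)c1 | intermediate
15 | 4-[dimethyl(phenyl)silyloxy]-7-methoxy-3-[4-methoxy-2-(triisopropylsilyloxy)phenyl]-6-(3-methylbut-2-enyl)-2H-chromene | COc1ccc(C2=C(O[Si](C)(C)c3ccccc3)c3cc(CC=C(C)C)c(OC)cc3OC2)c(O[Si](C(C)C)(C(C)C)C(C)C)c1 | intermediate
16 | (3S)-7-methoxy-3-[4-methoxy-2-(triisopropylsilyloxy)phenyl]-6-(3-methylbut-2-enyl)chroman-4-one | COc1ccc([C@H]2COc3cc(OC)c(CC=C(C)C)cc3C2=O)c(O[Si](C(C)C)(C(C)C)C(C)C)c1 | intermediate
17 | (3S)-3-(2-hydroxy-4-methoxyphenyl)-7-methoxy-6-(3-methylbut-2-enyl)chroman-4-one | COc1ccc([C@H]2COc3cc(OC)c(CC=C(C)C)cc3C2=O)c(O)c1 | target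

## Step count and least certain steps

Total: 10 steps. Longest linear sequence: 8 steps (1, 2, 5, 6, 7, 8, 9, 10; the branch of steps 3 and 4 is equally long and joins at step 5).

**Step 7 (key step).** Four things could go wrong.

- Carbene transfer to the arylpalladium before CO uptake would close a five-membered ring instead of ring C.
- The hydrazone anion could lose the ring A aryloxide by 1,4-elimination before the sulfinate leaves, because the aryloxide is a fair leaving group β to the anionic nitrogen.
- The diazo compound could undergo a 1,2-hydride shift, or the carbene could be carbonylated to a ketene.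
- The C3-palladium intermediate could lose the ring oxygen, which would stop turnover.

The fallback uses the documented intermolecular form of the coupling and closes ring C afterwards through oxygen. It sets out from 4 and 6 (with 10 and 12) and returns to the route at 15. Ketone 6 would be condensed with 10 to the tosylhydrazone F1, and phenol 4 acetylated (Ac2O, pyridine) to the aryl acetate F2. F1, F2 and 12 would then be coupled (Pd(PPh3)4, K2CO3, CO, dioxane, 80 °C). The diazo compound F3 (not isolated) released from F1 is taken up by the aroylpalladium iodide derived from F2, and β-hydride elimination from the methyl group gives the 2-arylpropenone F4. Brief methanolysis of the acetate (catalytic K2CO3, MeOH–THF, 0 °C) frees the phenoxide, which closes ring C by 6-endo oxa-Michael addition to the racemic ketone F5. Silylation of F5 (PhMe2SiCl, NaI, Et3N, MeCN) gives 15.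

**Step 9.** Facial selectivity could be poor because the 3-aryl group carries a bulky ortho-silyloxy substituent and the ring holds an oxygen that the model substrates lack. Phenol could protonate without the catalyst. The strong acid could enolise the product or protonate the prenyl alkene. The sense of induction is not secured. The fallback sets C3 by reduction with dynamic kinetic resolution; it sets out from 14 and returns at 16. Transfer hydrogenation of 14 with RuCl(p-cymene)[(S,S)-TsDPEN] and HCO2H/Et3N (EtOAc, 40 °C) would reduce the enone in the flask to the racemic ketone F5. Its C3 epimers interconvert under the amine while one is reduced faster, which should give the cis-alcohol F6 (3S,4S; the S,S ligand is expected to give 4S by analogy with aryl alkyl ketones, the mirror-image ligand being used otherwise). Oxidation of F6 with Dess–Martin periodinane and NaHCO3 in CH2Cl2 at 0 °C then gives 16.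

**Step 8.** Addition could be sluggish or 1,2-selective at the vinylogous ester, the alkene could be isomerised by a rhodium hydride, and the silyl enol ether could hydrolyse on handling. The fallback replaces the catalytic hydrosilylation by a stoichiometric hydride conjugate addition with enolate trapping; it sets out from 14 and returns at 15. LiBH(s-Bu)3 in THF at −78 °C should add hydride to C2 to give the lithium enolate F7 (not isolated), which is silylated in the same flask with PhMe2SiCl and worked up without water to give 15.

**Step 1.** Coupling could occur at the substituted γ-terminus of the allyl unit (reverse prenyl), oxidative addition into the very electron-rich bromophenoxide could be slow, and the allylboronate could be protodeboronated in hot aqueous base. The fallback changes from cross-coupling to alkylation of an aryl anion; it sets out from 1 and returns at 3. 1 would be silylated (TBSCl, imidazole, DMF) to the silyl ether F8. Bromine–lithium exchange (n-BuLi, THF, −78 °C) gives the aryllithium F9 (not isolated), which is alkylated at the primary carbon of prenyl bromide in the presence of CuBr·SMe2 (10 mol %) to the prenylated silyl ether F10. Bu4NF in THF then frees 3.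

**Step 5.** The phenoxide of 4 could take the silyl group from the ortho-acyl aryl silyl ether, whose phenoxide is a good leaving group; the freed 2'-phenoxide would then close onto the CH2Br carbon. The fallback forms the O1–C2 bond by conjugate addition to an azoalkene and gives the hydrazone directly; it sets out from 8 and 4 (with 10) and returns at 11, replacing steps 5 and 6. 8 would first be condensed with 10 (Et2O–MeOH, 0 °C) to the α-bromo tosylhydrazone F11. Na2CO3 in CH2Cl2 at 0 °C eliminates HBr to the azoalkene F12 (not isolated), and phenol 4 adds to its terminal carbon to give 11.

## Further compounds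

F1 | step 7 | N'-{1-[4-methoxy-2-(triisopropylsilyloxy)phenyl]ethylidene}-4-methylbenzenesulfonohydrazide | CC(=NNS(=O)(=O)c1ccc(C)cc1)c1ccc(OC)cc1O[Si](C(C)C)(C(C)C)C(C)C
F2 | step 7 | 2-iodo-5-methoxy-4-(3-methylbut-2-enyl)phenyl acetate | COc1cc(OC(C)=O)c(I)cc1CC=C(C)C
F3 | step 7 | 1-(1-diazoethyl)-4-methoxy-2-(triisopropylsilyloxy)benzene (not isolated) | CC(=[N+]=[N-])c1ccc(OC)cc1O[Si](C(C)C)(C(C)C)C(C)C
F4 | step 7 | 5-methoxy-2-{2-[4-methoxy-2-(triisopropylsilyloxy)phenyl]prop-2-enoyl}-4-(3-methylbut-2-enyl)phenyl acetate | C=C(C(=O)c1cc(CC=C(C)C)c(OC)cc1OC(C)=O)c1ccc(OC)cc1O[Si](C(C)C)(C(C)C)C(C)C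
F5 | step 7 | racemic 7-methoxy-3-[4-methoxy-2-(triisopropylsilyloxy)phenyl]-6-(3-methylbut-2-enyl)chroman-4-one | COc1ccc(C2COc3cc(OC)c(CC=C(C)C)cc3C2=O)c(O[Si](C(C)C)(C(C)C)C(C)C)c1
F6 | step 9 | (3S,4S)-7-methoxy-3-[4-methoxy-2-(triisopropylsilyloxy)phenyl]-6-(3-methylbut-2-enyl)chroman-4-ol | COc1ccc([C@H]2COc3cc(OC)c(CC=C(C)C)cc3[C@H]2O)c(O[Si](C(C)C)(C(C)C)C(C)C)c1
F7 | step 8 | lithium 7-methoxy-3-[4-methoxy-2-(triisopropylsilyloxy)phenyl]-6-(3-methylbut-2-enyl)-2H-chromen-4-olate (not isolated) | [Li+].COc1ccc(C2=C([O-])c3cc(CC=C(C)C)c(OC)cc3OC2)c(O[Si](C(C)C)(C(C)C)C(C)C)c1
F8 | step 1 | (4-bromo-3-methoxyphenoxy)(tert-butyl)dimethylsilane | COc1cc(O[Si](C)(C)C(C)(C)C)ccc1Br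
F9 | step 1 | [4-(tert-butyldimethylsilyloxy)-2-methoxyphenyl]lithium (not isolated) | [Li]c1ccc(O[Si](C)(C)C(C)(C)C)cc1OC
F10 | step 1 | tert-butyl[3-methoxy-4-(3-methylbut-2-enyl)phenoxy]dimethylsilane | COc1cc(O[Si](C)(C)C(C)(C)C)ccc1CC=C(C)C
F11 | step 5 | N'-{2-bromo-1-[4-methoxy-2-(triisopropylsilyloxy)phenyl]ethylidene}-4-methylbenzenesulfonohydrazide | BrCC(=NNS(=O)(=O)c1ccc(C)cc1)c1ccc(OC)cc1O[Si](C(C)C)(C(C)C)C(C)C
F12 | step 5 | 1-[4-methoxy-2-(triisopropylsilyloxy)phenyl]-1-(tosyldiazenyl)ethene (not isolated) | C=C(N=NS(=O)(=O)c1ccc(C)cc1)c1ccc(OC)cc1O[Si](C(C)C)(C(C)C)C(C)C
A1 | alternative 1 | 2-diazo-1-[2,4-dimethoxy-5-(3-methylbut-2-enyl)phenyl]-2-[2-(tert-butyldimethylsilyloxy)-4-methoxyphenyl]ethanone | COc1ccc(C(=[N+]=[N-])C(=O)c2cc(CC=C(C)C)c(OC)cc2OC)c(O[Si](C)(C)C(C)(C)C)c1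
A2 | alternative 1 | (3S)-3-[2-(tert-butyldimethylsilyloxy)-4-methoxyphenyl]-7-methoxy-6-(3-methylbut-2-enyl)chroman-4-one | COc1ccc([C@H]2COc3cc(OC)c(CC=C(C)C)cc3C2=O)c(O[Si](C)(C)C(C)(C)C)c1
A3 | alternative 2 | (E)-1-diazo-4-[7-methoxy-6-(3-methylbut-2-enyl)-4-oxo-4H-chromen-3-yl]but-3-en-2-one | [N-]=[N+]=CC(=O)/C=C/c1coc2cc(OC)c(CC=C(C)C)cc2c1=O
A4 | alternative 2 | methoxyethyne (methoxyacetylene) | COC#C
A5 | alternative 2 | 3-(2-hydroxy-4-methoxyphenyl)-7-methoxy-6-(3-methylbut-2-enyl)chromen-4-one | COc1ccc(-c2coc3cc(OC)c(CC=C(C)C)cc3c2=O)c(O)c1
A6 | alternative 3 | 7-methoxy-2,2-dimethyl-6-(3-methylbut-2-enyl)-4H-1,3-benzodioxin-4-one | COc1cc2OC(C)(C)OC(=O)c2cc1CC=C(C)C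
A7 | alternative 3 | 4-methoxy-1-(2-methoxyethenyl)-2-(triisopropylsilyloxy)benzene (E/Z mixture) | COC=Cc1ccc(OC)cc1O[Si](C(C)C)(C(C)C)C(C)C
A8 | alternative 3 | 3-methoxy-4-(3-methylbut-2-enyl)-6-(oxomethylidene)cyclohexa-2,4-dien-1-one | COC1=CC(=O)C(=C=O)C=C1CC=C(C)C
A9 | alternative 3 | 2,7-dimethoxy-3-[4-methoxy-2-(triisopropylsilyloxy)phenyl]-6-(3-methylbut-2-enyl)chroman-4-one (racemic, mixture of diastereomers) | COc1ccc(C2C(OC)Oc3cc(OC)c(CC=C(C)C)cc3C2=O)c(O[Si](C(C)C)(C(C)C)C(C)C)c1
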